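**Direct plan and its weak steps**

A direct plan would follow the biosynthesis: geranylgeraniol would be silylated, its terminal E-methyl oxidised with SeO2 to the ω-allylic alcohol A1, and the oxygen moved by Sharpless epoxidation, hydride opening and re-closure to the terminal 2,2-disubstituted oxirane A2. A2 would be cyclised with MeAlCl2 to the 19-acetoxylabdadiene A3, followed by allylic hydroxylation at C7 and desilylation.
- The epoxide-initiated bicyclisation of A2 would be the weakest step. No cation–olefin cascade is known to start from a terminal 1,1-disubstituted oxirane. C4 would be set only by a CH3 versus CH2O–Al preference in the transition state, and proton loss would have to choose C17 over C7 and C9. All four ring stereocentres would rest on this one unproven step.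
- The SeO2 oxidation of the silylated tetraene to A1 would have to pick one of many allylic positions and be stopped at partial conversion with recycling.
- The epoxidation / LiAlH4 / tosyl-imidazole stretch from A1 to A2 would be three steps that form no C–C bond and only relocate one oxygen, while the enantiopurity of the whole route would hang on them.

**Retrosynthetic overview of the new route**

Ring B is made first: an organocatalytic Michael/aldol pair gives the (S)-cyclohexenone 6, which already carries C5 and its acetate arm (C4, C19).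
Ring A is then annulated onto ring B by two new bonds: C10–C1 (anti-selective copper-catalysed 1,4-addition of a 3-chloropropyl Grignard reagent, which sets quaternary C10 and hence the trans ring fusion) and C3–C4 (ester enolate alkylation). C4 is made quaternary in the same flask by methylation under control of the axial C10 methyl (19-ester axial).
The masked C8 ketone then delivers C9 (Mukaiyama–Michael addition, thermodynamic 9β chain), C8=C17 (Wittig) and 7α-OH (SeO2). The 13E-allylic alcohol comes from zirconium-catalysed carboalumination–iodination of a terminal alkyne and a final Stille hydroxymethylation, so no hydroxyl protecting group is needed.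
The design uses no cation–olefin cyclisation, no polyene oxidation and no oxygen relocation. The rings close in the order B then A, and C4 rests on a substrate-controlled enolate alkylation instead of a CH3/CH2O choice in a cyclisation.

Key step: step 4

Assumption: the (S)-diarylprolinol silyl ether is taken to give the (S)-Michael adduct 3, the facial sense usual for its enamine Michael additions (the (R)-catalyst would be used otherwise); ring positions are given in labdane numbering.

**Route**

Step 1
Reactants: 1 methyl 4-oxobutanoate; 2 but-3-en-2-one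
Product: 4 methyl 2-[(1S)-4-oxocyclohex-2-en-1-yl]acetate, via keto aldehyde 3 (not isolated)
Conditions: (S)-α,α-diphenylprolinol trimethylsilyl ether (10 mol %), PhCO2H (10 mol %), neat, 4 °C; then p-TsOH·H2O (10 mol %), toluene, 60 °C
Reagents that add atoms: none
Why: Enamine-catalysed Michael addition of the aldehyde to the enone creates the C5 stereocentre because the diarylprolinol ether shields one face of the E-enamine of 1, and the acid-promoted intramolecular aldol condensation of the methyl ketone onto the aldehyde then closes ring B as a 4-substituted cyclohexenone without touching that centre.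

Step 2
Reactants: 4 methyl 2-[(1S)-4-oxocyclohex-2-en-1-yl]acetate
Product: 6 methyl 2-[(1S)-2-methyl-4-oxocyclohex-2-en-1-yl]acetate, via silyl enol ether 5 (not isolated)
Conditions: MeMgBr, CuI (10 mol %), Me3SiCl, THF, −78 °C; then Pd(OAc)2 (10 mol %), O2 (1 atm), DMSO, rt
Reagents that add atoms: methylmagnesium bromide, C[Mg]Br
Why: Copper-catalysed conjugate addition of MeMgBr trapped as the silyl enol ether, followed by Saegusa–Ito dehydrogenation, should install the C10 methyl group (C20) and restore the enone; the transient C10 stereocentre is erased and C5 is untouched.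

Step 3
Reactants: 6 methyl 2-[(1S)-2-methyl-4-oxocyclohex-2-en-1-yl]acetate; 7 1-bromo-3-chloropropane
Product: 8 methyl 2-[(1S,2S)-2-(3-chloropropyl)-2-methyl-4-(triethylsilyloxy)cyclohex-3-en-1-yl]acetate
Conditions: 7, Mg, THF, 0 °C (Grignard reagent); then 6, CuBr·SMe2 (10 mol %), Et3SiCl, HMPA, THF, −78 °C; Et3N, aq. NaHCO3
Reagents that add atoms: chlorotriethylsilane, CC[Si](Cl)(CC)CC
Why: Silyl chloride-accelerated copper-catalysed conjugate addition to the β,β-disubstituted enone should create quaternary C10; allylic 1,2-strain with the C10 methyl holds the C5 arm pseudoaxial so the nucleophile enters anti to it (C1 trans to C4, C20 cis), and O-silylation fixes the enolate regiospecifically as the C8–C9 triethylsilyl enol ether.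

Step 4
Reactants: 8 methyl 2-[(1S,2S)-2-(3-chloropropyl)-2-methyl-4-(triethylsilyloxy)cyclohex-3-en-1-yl]acetate
Product: 10 methyl (1S,4aS,8aR)-1,4a-dimethyl-6-(triethylsilyloxy)-1,2,3,4,4a,7,8,8a-octahydronaphthalene-1-carboxylate, via cyclised ester 9 (not isolated)
Conditions: KN(SiMe3)2 (1.1 equiv), THF, −78 to 0 °C; then LiN(i-Pr)2 (1.5 equiv), −78 °C, MeI, DMPU, −78 to −20 °C
Reagents that add atoms: iodomethane, CI
Why: KN(SiMe3)2 converts the acetate arm into its potassium ester enolate, which displaces the primary chloride in a 6-exo-tet SN2 ring closure (C3–C4) that completes ring A; the closest known reaction type is the annulation of enones by conjugate addition of an ω-chloroalkyl copper reagent followed by intramolecular enolate alkylation, here turned from the ketone to the ester enolate. The ring fusion is not formed in this step and is therefore fixed as trans by step 3, which put C1 and C4 on opposite faces of ring B. A second deprotonation gives the exocyclic ester enolate at C4, and MeI should approach it equatorially from the α-face because the β-face is blocked by the 1,3-diaxial C10 methyl, leaving the ester axial (4β-CO2Me, 4α-CH3; 4S), as in alkylations of related 10-methyl-trans-decalin-4-carboxylate enolates. The step needs chemoselectivity for the ester over the ketone α-carbon C9, which the triethylsilyl enol ether secures by masking the ketone and resisting silyl transfer, so that a five-ring closure at C9 cannot compete.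

Step 5
Reactants: 10 methyl (1S,4aS,8aR)-1,4a-dimethyl-6-(triethylsilyloxy)-1,2,3,4,4a,7,8,8a-octahydronaphthalene-1-carboxylate; 11 acrolein
Product: 12 methyl (1S,4aS,8aR)-1,4a-dimethyl-6-oxo-5-(3-oxopropyl)decahydronaphthalene-1-carboxylate (C9 epimers)
Conditions: acrolein (3 equiv), BF3·OEt2 (0.3 equiv), i-PrOH (1.2 equiv), MeNO2–CH2Cl2, −78 to −30 °C
Reagents that add atoms: none
Why: In this Mukaiyama–Michael addition the Lewis acid-activated acrolein should be attacked by C9 of the regio-defined silyl enol ether while the alcohol takes up the silyl group, which forms the C9–C11 bond and unmasks the C8 ketone; C9 stays epimerisable and is set in step 6.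

Step 6
Reactants: 12 methyl (1S,4aS,8aR)-1,4a-dimethyl-6-oxo-5-(3-oxopropyl)decahydronaphthalene-1-carboxylate
Product: 13 methyl (1S,4aS,5R,8aR)-5-(but-3-yn-1-yl)-1,4a-dimethyl-6-oxodecahydronaphthalene-1-carboxylate
Conditions: dimethyl (1-diazo-2-oxopropyl)phosphonate, K2CO3, MeOH, 0 °C to rt
Reagents that add atoms: dimethyl (1-diazo-2-oxopropyl)phosphonate, COP(=O)(OC)C(=[N+]=[N-])C(C)=O
Why: Ohira–Bestmann homologation should convert the aldehyde into the terminal alkyne C13≡C14 while the hindered ketone is left alone (its bridged aldol with the aldehyde is reversible), and K2CO3/MeOH should equilibrate C9 to the equatorial 9β side chain (9α-H).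

Step 7
Reactants: 13 methyl (1S,4aS,5R,8aR)-5-(but-3-yn-1-yl)-1,4a-dimethyl-6-oxodecahydronaphthalene-1-carboxylate
Product: 14 methyl (1S,4aR,5S,8aR)-5-(but-3-yn-1-yl)-1,4a-dimethyl-6-methylidenedecahydronaphthalene-1-carboxylate
Conditions: Ph3PCH3Br, KOt-Bu, THF, rt to 60 °C
Reagents that add atoms: methyltriphenylphosphonium bromide, C[P+](c1ccccc1)(c1ccccc1)c1ccccc1.[Br-]
Why: Wittig methylenation of the C8 ketone should give the 8(17)-exocyclic alkene; the ylide is too weak a base to deprotonate the terminal alkyne, and the hindered axial ester is inert.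

Step 8
Reactants: 14 methyl (1S,4aR,5S,8aR)-5-(but-3-yn-1-yl)-1,4a-dimethyl-6-methylidenedecahydronaphthalene-1-carboxylate
Product: 15 [(1S,4aR,5S,8aR)-5-(but-3-yn-1-yl)-1,4a-dimethyl-6-methylidenedecahydronaphthalen-1-yl]methanol
Conditions: LiAlH4, THF, 0 °C to rt; aq. NaOH work-up
Reagents that add atoms: none
Why: Hydride reduction of the neopentyl axial ester should give the C19 primary alcohol while the alkene, the alkyne and all stereocentres are untouched.

Step 9
Reactants: 15 [(1S,4aR,5S,8aR)-5-(but-3-yn-1-yl)-1,4a-dimethyl-6-methylidenedecahydronaphthalen-1-yl]methanol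
Product: 16 [(1S,4aR,5S,8aR)-5-[(3E)-4-iodo-3-methylbut-3-en-1-yl]-1,4a-dimethyl-6-methylidenedecahydronaphthalen-1-yl]methanol
Conditions: Me3Al (4 equiv), Cp2ZrCl2 (0.3 equiv), CH2Cl2, 0 °C to rt; then I2, THF, −30 to 0 °C; aq. Na2S2O3
Reagents that add atoms: trimethylaluminium, C[Al](C)C; iodine, II
Why: Zirconium-catalysed carboalumination (syn addition of CH3–Al across the terminal alkyne, CH3 to the internal carbon) followed by iodinolysis with retention should give the E-alkenyl iodide, so C16 and the 13E geometry are set in one step; the hydroxyl group is carried as its aluminium alkoxide and the 1,1-disubstituted alkene does not react.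

Step 10
Reactants: 16 [(1S,4aR,5S,8aR)-5-[(3E)-4-iodo-3-methylbut-3-en-1-yl]-1,4a-dimethyl-6-methylidenedecahydronaphthalen-1-yl]methanol
Product: 17 [(1S,4aR,5S,8aR)-5-[(3E)-4-iodo-3-methylbut-3-en-1-yl]-1,4a-dimethyl-6-methylidenedecahydronaphthalen-1-yl]methyl acetate
Conditions: Ac2O, pyridine, DMAP (cat.), CH2Cl2, 0 °C to rt
Reagents that add atoms: acetic anhydride, CC(=O)OC(C)=O
Why: Standard O-acylation of the only hydroxyl group installs the 19-acetate.

Step 11
Reactants: 17 [(1S,4aR,5S,8aR)-5-[(3E)-4-iodo-3-methylbut-3-en-1-yl]-1,4a-dimethyl-6-methylidenedecahydronaphthalen-1-yl]methyl acetate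
Product: 18 [(1S,4aS,5R,7R,8aR)-7-hydroxy-5-[(3E)-4-iodo-3-methylbut-3-en-1-yl]-1,4a-dimethyl-6-methylidenedecahydronaphthalen-1-yl]methyl acetate
Conditions: SeO2 (0.5 equiv), t-BuOOH (2 equiv), CH2Cl2, 0 °C to rt
Reagents that add atoms: selenium dioxide, O=[Se]=O (oxygen carrier); tert-butyl hydroperoxide, CC(C)(C)OO (terminal oxygen source)
Why: In this SeO2 allylic hydroxylation (ene reaction at C17, then [2,3]-sigmatropic shift) the axial 7α-H should be taken in preference to the hindered C9–H and oxygen returned to C7 on the α-face away from the C10 methyl (7R), while the electron-poor iodoalkene is a poor ene partner.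

Step 12
Reactants: 18 [(1S,4aS,5R,7R,8aR)-7-hydroxy-5-[(3E)-4-iodo-3-methylbut-3-en-1-yl]-1,4a-dimethyl-6-methylidenedecahydronaphthalen-1-yl]methyl acetate
Product: 19 19-acetoxylabda-8(17),13E-diene-7α,15-diol
Conditions: Bu3SnCH2OH (1.5 equiv), Pd(PPh3)4 (5 mol %), dioxane, 90 °C
Reagents that add atoms: (tributylstannyl)methanol, CCCC[Sn](CCCC)(CCCC)CO
Why: In this Stille coupling, oxidative addition of zerovalent palladium to the alkenyl iodide, selective transfer of the hydroxymethyl group from tin and reductive elimination should give the allylic alcohol with retention of the E geometry; the free hydroxyl group, the acetate and the exocyclic alkene are tolerated.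

**Compound list**

1 | methyl 4-oxobutanoate | COC(=O)CCC=O | starting material
2 | but-3-en-2-one (methyl vinyl ketone) | CC(=O)C=C | starting material
3 | methyl (3S)-3-formyl-6-oxoheptanoate | CC(=O)CC[C@@H](CC(=O)OC)C=O | intermediate
4 | methyl 2-[(1S)-4-oxocyclohex-2-en-1-yl]acetate | O=C1CC[C@@H](CC(=O)OC)C=C1 | intermediate
5 | methyl 2-[(1S,2S)-2-methyl-4-(trimethylsilyloxy)cyclohex-3-en-1-yl]acetate (methyl trans to the acetate arm) | C[Si](C)(C)OC1=C[C@@H](C)[C@H](CC(=O)OC)CC1 | intermediate
6 | methyl 2-[(1S)-2-methyl-4-oxocyclohex-2-en-1-yl]acetate | O=C1CC[C@@H](CC(=O)OC)C(C)=C1 | intermediate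
7 | 1-bromo-3-chloropropane | ClCCCBr | starting material
8 | methyl 2-[(1S,2S)-2-(3-chloropropyl)-2-methyl-4-(triethylsilyloxy)cyclohex-3-en-1-yl]acetate (chloropropyl trans to the acetate arm) | CC[Si](CC)(CC)OC1=C[C@@](C)(CCCCl)[C@H](CC(=O)OC)CC1 | intermediate
9 | methyl (4aS,8aS)-4a-methyl-6-(triethylsilyloxy)-1,2,3,4,4a,7,8,8a-octahydronaphthalene-1-carboxylate (trans-fused, both C4 epimers) | CC[Si](CC)(CC)OC=1CC[C@H]2C(C(=O)OC)CCC[C@]2(C)C=1 | intermediate
10 | methyl (1S,4aS,8aR)-1,4a-dimethyl-6-(triethylsilyloxy)-1,2,3,4,4a,7,8,8a-octahydronaphthalene-1-carboxylate (4α-CH3, 4β-CO2Me, 5α-H, 10β-CH3) | CC[Si](CC)(CC)OC=1CC[C@H]2[C@@](C)(C(=O)OC)CCC[C@]2(C)C=1 | intermediate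
11 | acrolein (prop-2-enal) | C=CC=O | starting material
12 | methyl (1S,4aS,8aR)-1,4a-dimethyl-6-oxo-5-(3-oxopropyl)decahydronaphthalene-1-carboxylate (C9 epimers) | O=C1CC[C@H]2[C@@](C)(C(=O)OC)CCC[C@]2(C)C1CCC=O | intermediate
13 | methyl (1S,4aS,5R,8aR)-5-(but-3-yn-1-yl)-1,4a-dimethyl-6-oxodecahydronaphthalene-1-carboxylate (9α-H) | O=C1CC[C@H]2[C@@](C)(C(=O)OC)CCC[C@]2(C)[C@H]1CCC#C | intermediate
14 | methyl (1S,4aR,5S,8aR)-5-(but-3-yn-1-yl)-1,4a-dimethyl-6-methylidenedecahydronaphthalene-1-carboxylate | C=C1CC[C@H]2[C@@](C)(C(=O)OC)CCC[C@]2(C)[C@H]1CCC#C | intermediate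
15 | [(1S,4aR,5S,8aR)-5-(but-3-yn-1-yl)-1,4a-dimethyl-6-methylidenedecahydronaphthalen-1-yl]methanol | C=C1CC[C@H]2[C@@](C)(CO)CCC[C@]2(C)[C@H]1CCC#C | intermediate
16 | [(1S,4aR,5S,8aR)-5-[(3E)-4-iodo-3-methylbut-3-en-1-yl]-1,4a-dimethyl-6-methylidenedecahydronaphthalen-1-yl]methanol | C=C1CC[C@H]2[C@@](C)(CO)CCC[C@]2(C)[C@H]1CC/C(C)=C/I | intermediate
17 | [(1S,4aR,5S,8aR)-5-[(3E)-4-iodo-3-methylbut-3-en-1-yl]-1,4a-dimethyl-6-methylidenedecahydronaphthalen-1-yl]methyl acetate | C=C1CC[C@H]2[C@@](C)(COC(C)=O)CCC[C@]2(C)[C@H]1CC/C(C)=C/I | intermediate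
18 | [(1S,4aS,5R,7R,8aR)-7-hydroxy-5-[(3E)-4-iodo-3-methylbut-3-en-1-yl]-1,4a-dimethyl-6-methylidenedecahydronaphthalen-1-yl]methyl acetate (7α-OH) | C=C1[C@H](O)C[C@H]2[C@@](C)(COC(C)=O)CCC[C@]2(C)[C@H]1CC/C(C)=C/I | intermediate
19 | 19-acetoxylabda-8(17),13E-diene-7α,15-diol (4S,5R,7R,9R,10S) | C=C1[C@H](O)C[C@H]2[C@@](C)(COC(C)=O)CCC[C@]2(C)[C@H]1CC/C(C)=C/CO | target

**Step count and risks**

Total step count: 12. Longest linear sequence: 12 steps (from 1 and 2 to 19).

The three steps most likely to fail are step 5, step 3 and step 12.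

- **Step 5.** 1,2-Addition of the silyl enol ether to the aldehyde carbonyl, or oligomerisation of acrolein, may outrun the 1,4-addition at the hindered C9. Fallback: from 10, a palladium-catalysed Tsuji allylation of the silyl enol ether (allyl methyl carbonate, Pd2(dba)3, dppe, THF, 65 °C) would give the 9-allyl ketone methyl (1S,4aS,8aR)-1,4a-dimethyl-6-oxo-5-(prop-2-en-1-yl)decahydronaphthalene-1-carboxylate F1. An aldehyde-selective Wacker oxidation of its terminal alkene (PdCl2(PhCN)2, CuCl2, AgNO2, O2, t-BuOH–MeNO2) would then give aldehyde 12, where the route is rejoined.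

- **Step 3.** The γ-chloro Grignard reagent may be lost by 1,3-elimination to cyclopropane before transmetalation, or may attack the ester. Fallback: from 6, the stable Grignard reagent of benzyl 3-bromopropyl ether would be added under the same copper catalysis and trapped with Et3SiCl to give methyl 2-[(1S,2S)-2-[3-(benzyloxy)propyl]-2-methyl-4-(triethylsilyloxy)cyclohex-3-en-1-yl]acetate F2. Hydrogenolysis (H2, Pd/C, EtOAc, Et3N) would free methyl 2-[(1S,2S)-2-(3-hydroxypropyl)-2-methyl-4-(triethylsilyloxy)cyclohex-3-en-1-yl]acetate F3, and TsCl/pyridine would give methyl 2-[(1S,2S)-2-methyl-2-[3-(tosyloxy)propyl]-4-(triethylsilyloxy)cyclohex-3-en-1-yl]acetate F4. F4 would be closed and methylated under the conditions of step 4, rejoining the route at 10.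

- **Step 12.** Transfer of the hydroxymethyl group from tin may be slow, so that reduction or homocoupling of the alkenyl iodide takes over. Fallback: from 15, the alkenylalane of the carboalumination would be trapped with paraformaldehyde instead of iodine to give labda-8(17),13E-diene-15,19-diol F5. Acetylation of both hydroxyl groups would give 15,19-diacetoxylabda-8(17),13E-diene F6, and SeO2/t-BuOOH would give 15,19-diacetoxylabda-8(17),13E-dien-7α-ol F7. Methanolysis of the unhindered allylic acetate (K2CO3, MeOH, 0 °C), which should be faster than that of the neopentyl 19-acetate, would then give 19.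

**Further compounds**

F1 | step 5 | methyl (1S,4aS,8aR)-1,4a-dimethyl-6-oxo-5-(prop-2-en-1-yl)decahydronaphthalene-1-carboxylate (C9 epimers) | O=C1CC[C@H]2[C@@](C)(C(=O)OC)CCC[C@]2(C)C1CC=C
F2 | step 3 | methyl 2-[(1S,2S)-2-[3-(benzyloxy)propyl]-2-methyl-4-(triethylsilyloxy)cyclohex-3-en-1-yl]acetate | CC[Si](CC)(CC)OC1=C[C@@](C)(CCCOCc2ccccc2)[C@H](CC(=O)OC)CC1
F3 | step 3 | methyl 2-[(1S,2S)-2-(3-hydroxypropyl)-2-methyl-4-(triethylsilyloxy)cyclohex-3-en-1-yl]acetate | CC[Si](CC)(CC)OC1=C[C@@](C)(CCCO)[C@H](CC(=O)OC)CC1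
F4 | step 3 | methyl 2-[(1S,2S)-2-methyl-2-[3-(tosyloxy)propyl]-4-(triethylsilyloxy)cyclohex-3-en-1-yl]acetate | CC[Si](CC)(CC)OC1=C[C@@](C)(CCCOS(=O)(=O)c2ccc(C)cc2)[C@H](CC(=O)OC)CC1
F5 | step 12 | labda-8(17),13E-diene-15,19-diol | C=C1CC[C@H]2[C@@](C)(CO)CCC[C@]2(C)[C@H]1CC/C(C)=C/CO
F6 | step 12 | 15,19-diacetoxylabda-8(17),13E-diene | C=C1CC[C@H]2[C@@](C)(COC(C)=O)CCC[C@]2(C)[C@H]1CC/C(C)=C/COC(C)=O
F7 | step 12 | 15,19-diacetoxylabda-8(17),13E-dien-7α-ol | C=C1[C@H](O)C[C@H]2[C@@](C)(COC(C)=O)CCC[C@]2(C)[C@H]1CC/C(C)=C/COC(C)=O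
A1 | direct plan | (2E,6E,10E,14E)-16-(tert-butyldiphenylsilyloxy)-2,6,10,14-tetramethylhexadeca-2,6,10,14-tetraen-1-ol | OC/C(C)=C/CC/C(C)=C/CC/C(C)=C/CC/C(C)=C/CO[Si](c1ccccc1)(c1ccccc1)C(C)(C)C
A2 | direct plan | (S)-2-methyl-2-[(4E,8E,12E)-14-(tert-butyldiphenylsilyloxy)-4,8,12-trimethyltetradeca-4,8,12-trienyl]oxirane | C[C@@]1(CO1)CCC/C(C)=C/CC/C(C)=C/CC/C(C)=C/CO[Si](c1ccccc1)(c1ccccc1)C(C)(C)C
A3 | direct plan | 19-acetoxy-15-(tert-butyldiphenylsilyloxy)labda-8(17),13E-diene | C=C1CC[C@H]2[C@@](C)(COC(C)=O)CCC[C@]2(C)[C@H]1CC/C(C)=C/CO[Si](c1ccccc1)(c1ccccc1)C(C)(C)C
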